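**Retrosynthetic overview**
- Target ⇐ 1-ethynyl macrocycle (Markovnikov hydroxycarbonylation of the alkyne) ⇐ 11,12-epoxide (acetate SN2 opening at C11).
- Tetrahydrofuran (second ring, transannular): one-pot double Shi epoxidation of a macrocyclic 3Z,11E-dien-7-ol, then 5-exo opening of the cis-3,4-epoxide by O7.
- Fourteen-membered ring (first ring): C1–C2 bond from the enamine of a C15 aldehyde attacking a Z-configured π-allylpalladium at C2, the polar counterpart of the geranylgeranyl diphosphate cyclisation; the aldehyde then becomes the alkyne.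
- Open chain: Ni/Cr coupling (C7–C8) of a neryl acetate-derived aldehyde with a 2-bromo-1,5-diene built from hex-5-yn-1-ol (carboalumination, Negishi coupling).

Assumption: the presumed biosynthesis is C1–C2 cyclisation of a geranylgeranyl-type chain followed by transannular opening of a 3,4-epoxide by the C7 oxygen; the 3R,4R/cis-tetrahydrofuran array corresponds to anti opening of a cis-epoxide, so a 3Z olefin is carried (macrocycles are named with cembrane numbering: C1 bears the side chain, C2 lies towards C3=C4).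

**Route**

Step 1
Reactants: 1 neryl acetate [(2Z)-3,7-dimethylocta-2,6-dien-1-yl acetate]
Product: 3 (2Z)-3-methyl-6-oxohex-2-en-1-yl acetate, via ozonide 2 (not isolated)
Conditions: O3 (1.0 equiv), CH2Cl2, −78 °C; then Me2S, −78 °C to rt
Reagents that add atoms: ozone, [O-][O+]=O
Why: Chemoselective ozonolysis with reductive work-up, in which the electron-rich trisubstituted C6=C7 olefin reacts much faster with electrophilic ozone than the C2=C3 olefin deactivated by its allylic acetate, so only the isopropylidene end is cleaved, the Z olefin is kept and no stereocenter is formed.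

Step 2
Reactants: 4 hex-5-yn-1-ol
Product: 6 (5E)-6-iodo-5-methylhex-5-en-1-ol, via alkenylalane 5 (not isolated)
Conditions: Me3Al (3 equiv), Cp2ZrCl2 (0.25 equiv), CH2Cl2, 0 °C to rt; then I2, THF, −30 to 0 °C
Reagents that add atoms: trimethylaluminium, C[Al](C)C; iodine, II
Why: Negishi zirconium-catalysed carboalumination adds methyl and aluminium syn across the terminal alkyne (methyl to the internal carbon) and iodinolysis of the carbon–aluminium bond with retention gives the E-trisubstituted alkenyl iodide that becomes C11=C12, with no stereocenter formed.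

Step 3
Reactants: 7 3-bromobut-3-en-1-ol
Product: 8 2-bromo-4-iodobut-1-ene
Conditions: I2, PPh3, imidazole, CH2Cl2, 0 °C to rt
Reagents that add atoms: iodine, II
Why: Appel-type iodination in which the alkoxyphosphonium ion of the primary alcohol is displaced by iodide (SN2) while the alkenyl bromide is inert, with no stereocenter formed.

Step 4
Reactants: 6 (5E)-6-iodo-5-methylhex-5-en-1-ol, 8 2-bromo-4-iodobut-1-ene
Product: 10 (5E)-9-bromo-5-methyldeca-5,9-dien-1-ol, via alkylzinc iodide 9 (not isolated)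
Conditions: 8, Zn dust, LiCl, THF, 35 °C; then 6, [1,1'-bis(diphenylphosphino)ferrocene]palladium dichloride Pd(dppf)Cl2 (3 mol %), THF, rt
Reagents that add atoms: none
Why: Negishi sp3–sp2 cross-coupling in which zinc inserts only into the primary carbon–iodine bond of 8 and zerovalent palladium adds to the alkenyl iodide of 6 much faster than to the alkenyl bromide, so the E olefin is transferred with retention, the 2-bromoalkene survives and no stereocenter is formed.

Step 5
Reactants: 3 (2Z)-3-methyl-6-oxohex-2-en-1-yl acetate, 10 (5E)-9-bromo-5-methyldeca-5,9-dien-1-ol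
Product: 11 (2Z,6S,10E)-6,15-dihydroxy-3,11-dimethyl-7-methylidenepentadeca-2,10-dien-1-yl acetate
Conditions: CrCl2 (4 equiv), NiCl2 (0.1 equiv), N-[2-(4-isopropyl-4,5-dihydro-1,3-oxazol-2-yl)-6-methylphenyl]methanesulfonamide (Kishi ligand, the enantiomer that gives the S carbinol, 4.4 equiv), Et3N, THF, rt
Reagents that add atoms: none
Why: Asymmetric Nozaki–Hiyama–Kishi coupling in which nickel-catalysed formation of the alkenylchromium from the 2-bromo-1-alkene is followed by chemoselective addition to the aldehyde (allylic acetate and free hydroxyl tolerated), the chiral chromium–sulfonamide complex differentiating the aldehyde faces so that the carbinol carbon (C7 of the macrocycle) is set S by reagent control, with the sense of induction confirmed on the Mosher ester.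

Step 6
Reactants: 11 (2Z,6S,10E)-6,15-dihydroxy-3,11-dimethyl-7-methylidenepentadeca-2,10-dien-1-yl acetate
Product: 12 (2Z,6S,10E)-6-hydroxy-3,11-dimethyl-7-methylidene-15-oxopentadeca-2,10-dien-1-yl acetate
Conditions: 2,2,6,6-tetramethylpiperidin-1-oxyl (TEMPO, 0.1 equiv), PhI(OAc)2 (1.1 equiv), CH2Cl2, rt
Reagents that add atoms: none
Why: TEMPO-catalysed oxidation with PhI(OAc)2 oxidises the unhindered primary alcohol much faster than the secondary allylic alcohol and leaves the olefins, the allylic acetate and the C7 stereocenter untouched.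

Step 7
Reactants: 12 (2Z,6S,10E)-6-hydroxy-3,11-dimethyl-7-methylidene-15-oxopentadeca-2,10-dien-1-yl acetate
Product: 14 (1R,3Z,7S,11E)-4,12-dimethyl-8-methylidene-7-[(trimethylsilyl)oxy]cyclotetradeca-3,11-diene-1-carbaldehyde, via silyl ether 13 (not isolated)
Conditions: N,O-bis(trimethylsilyl)acetamide (1.2 equiv), THF, rt; then syringe-pump addition over 12 h to Pd(PPh3)4 (10 mol %), (S)-2-[diphenyl(trimethylsilyloxy)methyl]pyrrolidine (30 mol %), DMSO/THF, 0.002 mol/L, 25 °C
Reagents that add atoms: N,O-bis(trimethylsilyl)acetamide, CC(=N[Si](C)(C)C)O[Si](C)(C)C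
Why: Proposed new method: the catalytic enamine of the C15 aldehyde (nucleophilic at C1) attacks the less hindered CH2 terminus (C2) of the π-allylpalladium complex formed when zerovalent palladium ionises the Z-allylic acetate, which is the polar counterpart of the allyl cation–olefin cyclisation of geranylgeranyl diphosphate and closes the fourteen-membered ring at C1–C2; the diphenyl(silyloxy)methyl group of the (S)-amine shields one enamine face so that C1 is formed R (same facial sense as in its Michael and α-functionalisation reactions), the Z geometry is kept because syn–anti exchange would need a σ-bound palladium at the tertiary C4, silylation of O7 in the flask blocks the competing 5-exo O-allylation and high dilution suppresses oligomers; the closest known reactions are the intermolecular amine/palladium α-allylation of aldehydes with allyl acetates and its intramolecular version for five- and six-membered rings.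

Step 8
Reactants: 14 (1R,3Z,7S,11E)-4,12-dimethyl-8-methylidene-7-[(trimethylsilyl)oxy]cyclotetradeca-3,11-diene-1-carbaldehyde
Product: 15 (1R,3Z,7S,11E)-1-ethynyl-4,12-dimethyl-8-methylidenecyclotetradeca-3,11-dien-7-ol
Conditions: dimethyl (1-diazo-2-oxopropyl)phosphonate (1.5 equiv), K2CO3 (2 equiv), MeOH, 0 °C to rt (crude 14 used at once)
Reagents that add atoms: dimethyl (1-diazo-2-oxopropyl)phosphonate, COP(=O)(OC)C(=[N+]=[N-])C(C)=O
Why: Ohira–Bestmann (Seyferth–Gilbert) homologation through the diazomethylphosphonate anion formed in the flask and a 1,2-shift of the alkylidene carbene converts the aldehyde into the terminal alkyne with one added carbon, the aldehyde being consumed at 0 °C faster than it enolises so that C1 stays R, while the same K2CO3/MeOH medium removes the labile trimethylsilyl ether.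

Step 9
Reactants: 15 (1R,3Z,7S,11E)-1-ethynyl-4,12-dimethyl-8-methylidenecyclotetradeca-3,11-dien-7-ol
Product: 17 (1R,3R,4R,7S,11R,12R)-4,7:11,12-diepoxy-1-ethynyl-4,12-dimethyl-8-methylidenecyclotetradecan-3-ol, via bis-epoxide 16 (not isolated)
Conditions: 1,2:4,5-di-O-isopropylidene-β-D-erythro-2,3-hexodiulo-2,6-pyranose (Shi ketone from D-fructose, 0.6 equiv), Oxone (2KHSO5·KHSO4·K2SO4; 2.8 equiv KHSO5), K2CO3, Bu4NHSO4 (cat.), MeCN/CH2(OMe)2/aq. Na2B4O7 buffer pH 10.5, 0 °C; extract; then camphor-10-sulfonic acid (0.1 equiv), CH2Cl2, −20 °C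
Reagents that add atoms: potassium peroxymonosulfate (active salt of Oxone), [K+].[O-]S(=O)(=O)OO
Why: Shi asymmetric epoxidation followed by acid-catalysed transannular epoxide opening, in which the chiral dioxirane epoxidises only the two electron-rich trisubstituted olefins (the alkyne and the 1,1-disubstituted allylic olefin react far more slowly) on the face that makes each hydrogen-bearing olefin carbon R, giving the cis-(3R,4S)- and trans-(11R,12R)-epoxides, after which the C7 hydroxyl opens the 3,4-epoxide 5-exo at the tertiary C4 with inversion, so C3 is R (retained), C4 is R (inverted) and the tetrahydrofuran is cis-2,5-disubstituted, while the 11,12-epoxide has no 5-exo partner and survives.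

Step 10
Reactants: 17 (1R,3R,4R,7S,11R,12R)-4,7:11,12-diepoxy-1-ethynyl-4,12-dimethyl-8-methylidenecyclotetradecan-3-ol
Product: 18 (1R,3R,4R,7S,11S,12R)-4,7-epoxy-1-ethynyl-3,12-dihydroxy-4,12-dimethyl-8-methylidenecyclotetradecan-11-yl acetate
Conditions: CsOAc (3 equiv), AcOH (1.5 equiv), 18-crown-6 (0.2 equiv), DMF, 90 °C
Reagents that add atoms: acetic acid, CC(=O)O (delivered as acetate; caesium acetate, [Cs+].CC(=O)[O-], is the nucleophile and is regenerated)
Why: Base-catalysed SN2 opening of the trisubstituted epoxide by acetate under non-acidic conditions takes place at the less substituted carbon C11 with inversion (R to S) and leaves the C12–O bond untouched (12R tertiary alcohol), the acetic acid bound to excess acetate serving only to protonate the alkoxide so that acyl migration is suppressed and the 11-acetate/12-ol is obtained directly.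

Step 11
Reactants: 18 (1R,3R,4R,7S,11S,12R)-4,7-epoxy-1-ethynyl-3,12-dihydroxy-4,12-dimethyl-8-methylidenecyclotetradecan-11-yl acetate
Product: 19 2-[(1R,3R,4R,7S,11S,12R)-11-acetoxy-4,7-epoxy-3,12-dihydroxy-4,12-dimethyl-8-methylidenecyclotetradecyl]prop-2-enoic acid
Conditions: Pd(OAc)2 (3 mol %), 2-(diphenylphosphino)pyridine (12 mol %), CH3SO3H (6 mol %), CO (20 bar), H2O (5 equiv), THF, 50 °C
Reagents that add atoms: carbon monoxide, [C-]#[O+]; water, O
Why: Palladium-catalysed Markovnikov hydroxycarbonylation of the terminal alkyne (palladium hydride addition placing palladium on the internal carbon, CO insertion and hydrolysis of the acyl, as in the pyridylphosphine-based alkyne carbonylation) gives the α-substituted acrylic acid, the alkyne reacting far faster than the 1,1-disubstituted olefin and no stereocenter being touched.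

**Compound list**

1 | neryl acetate, (2Z)-3,7-dimethylocta-2,6-dien-1-yl acetate | CC(=O)OC/C=C(C)\CCC=C(C)C | starting material
2 | 5-[(3Z)-5-acetoxy-3-methylpent-3-en-1-yl]-3,3-dimethyl-1,2,4-trioxolane (ozonide) | CC(=O)OC/C=C(C)\CCC1OOC(C)(C)O1 | intermediate
3 | (2Z)-3-methyl-6-oxohex-2-en-1-yl acetate | CC(=O)OC/C=C(C)\CCC=O | intermediate
4 | hex-5-yn-1-ol | OCCCCC#C | starting material
5 | dimethylaluminium (5E)-6-(dimethylalumanyl)-5-methylhex-5-en-1-olate (alkenylalane) | C[Al](C)OCCCC/C(C)=C/[Al](C)C | intermediate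
6 | (5E)-6-iodo-5-methylhex-5-en-1-ol | OCCCC/C(C)=C/I | intermediate
7 | 3-bromobut-3-en-1-ol | OCCC(Br)=C | starting material
8 | 2-bromo-4-iodobut-1-ene | ICCC(Br)=C | intermediate
9 | (3-bromobut-3-en-1-yl)zinc iodide | I[Zn]CCC(Br)=C | intermediate
10 | (5E)-9-bromo-5-methyldeca-5,9-dien-1-ol | OCCCC/C(C)=C/CCC(Br)=C | intermediate
11 | (2Z,6S,10E)-6,15-dihydroxy-3,11-dimethyl-7-methylidenepentadeca-2,10-dien-1-yl acetate | CC(=O)OC/C=C(C)\CC[C@H](O)C(=C)CC/C=C(C)/CCCCO | intermediate
12 | (2Z,6S,10E)-6-hydroxy-3,11-dimethyl-7-methylidene-15-oxopentadeca-2,10-dien-1-yl acetate | CC(=O)OC/C=C(C)\CC[C@H](O)C(=C)CC/C=C(C)/CCCC=O | intermediate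
13 | (2Z,6S,10E)-3,11-dimethyl-7-methylidene-15-oxo-6-[(trimethylsilyl)oxy]pentadeca-2,10-dien-1-yl acetate | CC(=O)OC/C=C(C)\CC[C@H](O[Si](C)(C)C)C(=C)CC/C=C(C)/CCCC=O | intermediate
14 | (1R,3Z,7S,11E)-4,12-dimethyl-8-methylidene-7-[(trimethylsilyl)oxy]cyclotetradeca-3,11-diene-1-carbaldehyde | O=C[C@@H]1CC/C(C)=C/CCC(=C)[C@@H](O[Si](C)(C)C)CC/C(C)=C\C1 | intermediate
15 | (1R,3Z,7S,11E)-1-ethynyl-4,12-dimethyl-8-methylidenecyclotetradeca-3,11-dien-7-ol | C#C[C@@H]1CC/C(C)=C/CCC(=C)[C@@H](O)CC/C(C)=C\C1 | intermediate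
16 | (1R,3R,4S,7S,11R,12R)-3,4:11,12-diepoxy-1-ethynyl-4,12-dimethyl-8-methylidenecyclotetradecan-7-ol | C#C[C@@H]1CC[C@@]2(C)O[C@@H]2CCC(=C)[C@@H](O)CC[C@]3(C)O[C@@H]3C1 | intermediate
17 | (1R,3R,4R,7S,11R,12R)-4,7:11,12-diepoxy-1-ethynyl-4,12-dimethyl-8-methylidenecyclotetradecan-3-ol | C#C[C@@H]1CC[C@@]2(C)O[C@@H]2CCC(=C)[C@@H]3CC[C@@](C)(O3)[C@H](O)C1 | intermediate
18 | (1R,3R,4R,7S,11S,12R)-4,7-epoxy-1-ethynyl-3,12-dihydroxy-4,12-dimethyl-8-methylidenecyclotetradecan-11-yl acetate | C#C[C@@H]1CC[C@@](C)(O)[C@@H](OC(C)=O)CCC(=C)[C@@H]2CC[C@@](C)(O2)[C@H](O)C1 | intermediate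
19 | 2-[(1R,3R,4R,7S,11S,12R)-11-acetoxy-4,7-epoxy-3,12-dihydroxy-4,12-dimethyl-8-methylidenecyclotetradecyl]prop-2-enoic acid | C=C(C(=O)O)[C@@H]1CC[C@@](C)(O)[C@@H](OC(C)=O)CCC(=C)[C@@H]2CC[C@@](C)(O2)[C@H](O)C1 | target

**Step count and risk**

Total step count: 11. Longest linear sequence: 9 steps (steps 2, 4, 5, 6, 7, 8, 9, 10 and 11, from hex-5-yn-1-ol).

Most likely to fail, step 7 (macrocyclisation): a fourteen-membered ring by amine/palladium α-allylation has no precedent; oligomers, attack at the tertiary allyl terminus, Z to E leakage in the π-allyl complex and racemisation of the α-branched aldehyde are all possible. The fallback makes the C1–C2 bond intermolecularly by the precedented reaction and closes the ring at C7–C8; it sets out from 10 and 3 and comes back at 15. Oxidise 10 (TEMPO, PhI(OAc)2) to (5E)-9-bromo-5-methyldeca-5,9-dienal F1 and mask the aldehyde of 3 (HC(OMe)3, MeOH, pyridinium p-toluenesulfonate) as (2Z)-6,6-dimethoxy-3-methylhex-2-en-1-yl acetate F2. Join them with Pd(PPh3)4 and the same (S)-amine in DMSO at rt to (2R,5E)-9-bromo-2-[(2Z)-6,6-dimethoxy-3-methylhex-2-en-1-yl]-5-methyldeca-5,9-dienal F3, and homologate at once (Ohira–Bestmann) to (3R,6E)-10-bromo-3-[(2Z)-6,6-dimethoxy-3-methylhex-2-en-1-yl]-6-methylundeca-6,10-dien-1-yne F4. Unmask (pyridinium p-toluenesulfonate, acetone/H2O) to (4Z,7R,10E)-14-bromo-7-ethynyl-4,10-dimethylpentadeca-4,10,14-trienal F5, then close the ring by the intramolecular asymmetric Ni/Cr coupling (CrCl2, NiCl2, the ligand of step 5, high dilution), which gives 15.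

Second, step 10 (acetate opening): SN2 attack of a weak oxygen nucleophile at a secondary carbon next to a quaternary centre is slow, and attack at C12, elimination or acyl migration would erode regio- and stereocontrol. The fallback uses hydrolytic SN2 opening followed by tin-directed monoacetylation; it sets out from 17 and comes back at 18. Open the epoxide with hydroxide (NaOH, 1,4-dioxane/H2O, 100 °C; attack at C11 with inversion) to (1R,3R,4R,7S,11S,12R)-4,7-epoxy-1-ethynyl-4,12-dimethyl-8-methylidenecyclotetradecane-3,11,12-triol F11. Convert its 11,12-diol with Bu2SnO (toluene, reflux) into the 11,12-O-dibutylstannylene acetal F12, not isolated, and add AcCl at 0 °C, which acylates the secondary tin alkoxide O11 and leaves O3 and O12 free, giving 18.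

Third, step 9 (double epoxidation and cyclisation): two catalyst-controlled epoxidations on a flexible macrocycle may be overridden by ring conformation, the 1,1-disubstituted olefin may over-oxidise, and the 11,12-epoxide must survive the acid. The fallback stages the oxidations so that each is site-selective for electronic reasons; it sets out from 11 and comes back at 17.
- Epoxidise 11 with the same ketone/Oxone (1.3 equiv KHSO5); in the open chain only C11=C12 is an unhindered electron-rich olefin, giving (2Z,6S)-6-hydroxy-9-[(2R,3R)-3-(4-hydroxybutyl)-3-methyloxiran-2-yl]-3-methyl-7-methylidenenon-2-en-1-yl acetate F6.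
- Oxidise (TEMPO, PhI(OAc)2) to (2Z,6S)-6-hydroxy-3-methyl-9-[(2R,3R)-3-methyl-3-(4-oxobutyl)oxiran-2-yl]-7-methylidenenon-2-en-1-yl acetate F7.
- Silylate in the flask to (2Z,6S)-3-methyl-9-[(2R,3R)-3-methyl-3-(4-oxobutyl)oxiran-2-yl]-7-methylidene-6-[(trimethylsilyl)oxy]non-2-en-1-yl acetate F8 and cyclise as in step 7 to (1R,3Z,7S,11R,12R)-11,12-epoxy-4,12-dimethyl-8-methylidene-7-[(trimethylsilyl)oxy]cyclotetradec-3-ene-1-carbaldehyde F9.
- Ohira–Bestmann as in step 8 gives (1R,3Z,7S,11R,12R)-11,12-epoxy-1-ethynyl-4,12-dimethyl-8-methylidenecyclotetradec-3-en-7-ol F10.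
- A single Shi epoxidation of the one remaining trisubstituted olefin then gives 16, which is cyclised with acid to 17.

**Further compounds**

F1 | step 7 | (5E)-9-bromo-5-methyldeca-5,9-dienal | O=CCCC/C(C)=C/CCC(Br)=C
F2 | step 7 | (2Z)-6,6-dimethoxy-3-methylhex-2-en-1-yl acetate | CC(=O)OC/C=C(C)\CCC(OC)OC
F3 | step 7 | (2R,5E)-9-bromo-2-[(2Z)-6,6-dimethoxy-3-methylhex-2-en-1-yl]-5-methyldeca-5,9-dienal | O=C[C@@H](C/C=C(C)\CCC(OC)OC)CC/C(C)=C/CCC(Br)=C
F4 | step 7 | (3R,6E)-10-bromo-3-[(2Z)-6,6-dimethoxy-3-methylhex-2-en-1-yl]-6-methylundeca-6,10-dien-1-yne | C#C[C@@H](C/C=C(C)\CCC(OC)OC)CC/C(C)=C/CCC(Br)=C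
F5 | step 7 | (4Z,7R,10E)-14-bromo-7-ethynyl-4,10-dimethylpentadeca-4,10,14-trienal | C#C[C@@H](C/C=C(C)\CCC=O)CC/C(C)=C/CCC(Br)=C
F6 | step 9 | (2Z,6S)-6-hydroxy-9-[(2R,3R)-3-(4-hydroxybutyl)-3-methyloxiran-2-yl]-3-methyl-7-methylidenenon-2-en-1-yl acetate | CC(=O)OC/C=C(C)\CC[C@H](O)C(=C)CC[C@H]1O[C@]1(C)CCCCO
F7 | step 9 | (2Z,6S)-6-hydroxy-3-methyl-9-[(2R,3R)-3-methyl-3-(4-oxobutyl)oxiran-2-yl]-7-methylidenenon-2-en-1-yl acetate | CC(=O)OC/C=C(C)\CC[C@H](O)C(=C)CC[C@H]1O[C@]1(C)CCCC=O
F8 | step 9 | (2Z,6S)-3-methyl-9-[(2R,3R)-3-methyl-3-(4-oxobutyl)oxiran-2-yl]-7-methylidene-6-[(trimethylsilyl)oxy]non-2-en-1-yl acetate | CC(=O)OC/C=C(C)\CC[C@H](O[Si](C)(C)C)C(=C)CC[C@H]1O[C@]1(C)CCCC=O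
F9 | step 9 | (1R,3Z,7S,11R,12R)-11,12-epoxy-4,12-dimethyl-8-methylidene-7-[(trimethylsilyl)oxy]cyclotetradec-3-ene-1-carbaldehyde | O=C[C@@H]1CC[C@@]2(C)O[C@@H]2CCC(=C)[C@@H](O[Si](C)(C)C)CC/C(C)=C\C1
F10 | step 9 | (1R,3Z,7S,11R,12R)-11,12-epoxy-1-ethynyl-4,12-dimethyl-8-methylidenecyclotetradec-3-en-7-ol | C#C[C@@H]1CC[C@@]2(C)O[C@@H]2CCC(=C)[C@@H](O)CC/C(C)=C\C1
F11 | step 10 | (1R,3R,4R,7S,11S,12R)-4,7-epoxy-1-ethynyl-4,12-dimethyl-8-methylidenecyclotetradecane-3,11,12-triol | C#C[C@@H]1CC[C@@](C)(O)[C@@H](O)CCC(=C)[C@@H]2CC[C@@](C)(O2)[C@H](O)C1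
F12 | step 10 | 11,12-O-dibutylstannylene acetal of (1R,3R,4R,7S,11S,12R)-4,7-epoxy-1-ethynyl-4,12-dimethyl-8-methylidenecyclotetradecane-3,11,12-triol | C#C[C@@H]1CC[C@@]2(C)O[Sn](CCCC)(CCCC)O[C@H]2CCC(=C)[C@@H]3CC[C@@](C)(O3)[C@H](O)C1
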